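**Strategy.** The route rests on cutting the C3=C4 enol ether bond of ring B. O2–C3 is at the oxidation level of an ester between the C1 hydroxyl of a ring A vinyl carbinol and the (E)-enoic acid of the side chain, and C4 is a vinyl carbon on C4a. A titanium alkylidene carbonyl–olefin metathesis then closes ring B and forms C3=C4 in one operation, with every stereocentre of the target already in place. The precursor is the per-triethylsilylated ester of the L-isoleucine-derived acid with a 2-vinylcyclohexenylmethanol whose C6 ketone is masked as a silyl ether. Triethylsilyl groups throughout let the acid-labile C6 carbinol be unmasked by fluoride before MnO2 oxidation.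

Key step: step 21

Assumption: 3-[(4-methoxybenzyl)oxy]propanoic acid is taken as a catalogue compound, and the C6 oxygen is carried as the α epimer (cis to the C7 oxygen) because this centre is erased in the last step.

**Ring A (steps 1–11)**

Step 1
Reactants: 1 3-[(4-methoxybenzyl)oxy]propanoic acid; 2 (S)-4-benzyloxazolidin-2-one
Product: 4 (S)-4-benzyl-3-{3-[(4-methoxybenzyl)oxy]propanoyl}oxazolidin-2-one, via mixed pivalic anhydride 3 (not isolated)
Conditions: t-BuCOCl, Et3N, THF, −20 °C; then 2, LiCl, −20 °C to rt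
Reagents that add atoms: none
Why: N-acylation of an oxazolidinone by a mixed pivalic anhydride in the presence of LiCl and Et3N is a standard imide formation and touches no stereocentre.

Step 2
Reactants: 4 (S)-4-benzyl-3-{3-[(4-methoxybenzyl)oxy]propanoyl}oxazolidin-2-one; 5 methacrolein
Product: 7 (S)-4-benzyl-3-[(2S,3S)-3-hydroxy-2-{[(4-methoxybenzyl)oxy]methyl}-4-methylpent-4-enoyl]oxazolidin-2-one, via dibutylboron Z-enolate 6 (not isolated)
Conditions: Bu2BOTf, i-Pr2NEt, CH2Cl2, −78 to 0 °C; then 5, −78 to 0 °C; pH 7 buffer, MeOH, H2O2, 0 °C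
Reagents that add atoms: none
Why: In this Evans syn-aldol reaction the Z-boron enolate should react through a Zimmerman–Traxler chair on the face away from the benzyl group, which sets C8a (S) and C8 (S) as the syn pair, while the covalent boron enolate should not expel the β-alkoxide at low temperature.

Step 3
Reactants: 7 (S)-4-benzyl-3-[(2S,3S)-3-hydroxy-2-{[(4-methoxybenzyl)oxy]methyl}-4-methylpent-4-enoyl]oxazolidin-2-one
Product: 8 (2S,3S)-3-hydroxy-N-methoxy-2-{[(4-methoxybenzyl)oxy]methyl}-N,4-dimethylpent-4-enamide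
Conditions: MeNH(OMe)·HCl, AlMe3, CH2Cl2, −20 to 0 °C; aq. potassium sodium tartrate
Reagents that add atoms: N,O-dimethylhydroxylamine hydrochloride, CNOC.Cl
Why: Aluminium amide transamination of an aldol adduct with a free β-hydroxyl (Weinreb amide formation) should cleave the exocyclic acyl group selectively and release the auxiliary.

Step 4
Reactants: 8 (2S,3S)-3-hydroxy-N-methoxy-2-{[(4-methoxybenzyl)oxy]methyl}-N,4-dimethylpent-4-enamide
Product: 9 (2S,3S)-N-methoxy-2-{[(4-methoxybenzyl)oxy]methyl}-N,4-dimethyl-3-[(triethylsilyl)oxy]pent-4-enamide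
Conditions: Et3SiOTf, 2,6-lutidine, CH2Cl2, −78 to 0 °C
Reagents that add atoms: triethylsilyl trifluoromethanesulfonate, CC[Si](CC)(CC)OS(=O)(=O)C(F)(F)F
Why: Silylation of a secondary alcohol with a silyl triflate and 2,6-lutidine is routine and blocks retro-aldol cleavage and dehydration in the ketone stages that follow.

Step 5
Reactants: 9 (2S,3S)-N-methoxy-2-{[(4-methoxybenzyl)oxy]methyl}-N,4-dimethyl-3-[(triethylsilyl)oxy]pent-4-enamide
Product: 10 (5S,6S)-5-{[(4-methoxybenzyl)oxy]methyl}-7-methyl-6-[(triethylsilyl)oxy]octa-1,7-dien-4-one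
Conditions: CH2=CHCH2MgBr, THF, −78 to −40 °C; cold aq. NH4Cl
Reagents that add atoms: allylmagnesium bromide, C=CC[Mg]Br
Why: Grignard addition to a Weinreb amide stops at the chelated tetrahedral adduct, so a cold buffered quench should give the β,γ-unsaturated ketone without over-addition or enolisation at C8a.

Step 6
Reactants: 10 (5S,6S)-5-{[(4-methoxybenzyl)oxy]methyl}-7-methyl-6-[(triethylsilyl)oxy]octa-1,7-dien-4-one
Product: 11 (5S,6S)-6-{[(4-methoxybenzyl)oxy]methyl}-4-methyl-5-[(triethylsilyl)oxy]cyclohex-3-en-1-one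
Conditions: second-generation Grubbs catalyst (H2IMes)(PCy3)Cl2Ru=CHPh (5 mol %), 1,4-benzoquinone (10 mol %), CH2Cl2, 40 °C
Reagents that add atoms: none
Why: Ring-closing metathesis of a terminal alkene with a 1,1-disubstituted alkene to a trisubstituted cyclohexene (the C6=C7 bond of ring A) is within the scope of this catalyst, and benzoquinone suppresses double-bond migration by ruthenium hydrides.

Step 7
Reactants: 11 (5S,6S)-6-{[(4-methoxybenzyl)oxy]methyl}-4-methyl-5-[(triethylsilyl)oxy]cyclohex-3-en-1-one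
Product: 12 (2S,3S,4S,5S)-4,5-dihydroxy-2-{[(4-methoxybenzyl)oxy]methyl}-4-methyl-3-[(triethylsilyl)oxy]cyclohexan-1-one
Conditions: OsO4 (3 mol %), NMO, acetone/H2O, 0 °C to rt
Reagents that add atoms: N-methylmorpholine N-oxide, C[N+]1([O-])CCOCC1; water, O
Why: Catalytic syn-dihydroxylation with OsO4 should take the ring face anti to the allylic C8 silyloxy group, the usual sense for osmylation next to an allylic oxygen, which sets C7 with its hydroxyl trans to the C8 oxygen and puts the C6 hydroxyl cis to the C7 hydroxyl.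

Step 8
Reactants: 12 (2S,3S,4S,5S)-4,5-dihydroxy-2-{[(4-methoxybenzyl)oxy]methyl}-4-methyl-3-[(triethylsilyl)oxy]cyclohexan-1-one
Product: 13 (2S,3S,4S,5S)-2-{[(4-methoxybenzyl)oxy]methyl}-4-methyl-3,4,5-tris[(triethylsilyl)oxy]cyclohexan-1-one
Conditions: Et3SiOTf (3 equiv), 2,6-lutidine, CH2Cl2, −78 to 0 °C
Reagents that add atoms: triethylsilyl trifluoromethanesulfonate, CC[Si](CC)(CC)OS(=O)(=O)C(F)(F)F
Why: A silyl triflate silylates secondary and tertiary alcohols alike, so one operation should cap the C6 and C7 hydroxyls while the weak base leaves the ketone unenolised at low temperature.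

Step 9
Reactants: 13 (2S,3S,4S,5S)-2-{[(4-methoxybenzyl)oxy]methyl}-4-methyl-3,4,5-tris[(triethylsilyl)oxy]cyclohexan-1-one
Product: 14 (3S,4S,5S,6S)-6-{[(4-methoxybenzyl)oxy]methyl}-4-methyl-3,4,5-tris[(triethylsilyl)oxy]cyclohex-1-en-1-yl trifluoromethanesulfonate
Conditions: PhNTf2, KN(SiMe3)2 (added last), THF, −78 °C
Reagents that add atoms: N-phenylbis(trifluoromethanesulfonimide), O=S(=O)(N(c1ccccc1)S(=O)(=O)C(F)(F)F)C(F)(F)F
Why: Kinetic enolisation with a hindered amide base should remove a proton from the C5 methylene in preference to the substituted C8a methine, and trapping in situ as the enol triflate fixes the C4a=C5 bond before the C6 silyloxy group can be lost by β-elimination.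

Step 10
Reactants: 14 (3S,4S,5S,6S)-6-{[(4-methoxybenzyl)oxy]methyl}-4-methyl-3,4,5-tris[(triethylsilyl)oxy]cyclohex-1-en-1-yl trifluoromethanesulfonate
Product: 15 (3S,4S,5S,6S)-6-(hydroxymethyl)-4-methyl-3,4,5-tris[(triethylsilyl)oxy]cyclohex-1-en-1-yl trifluoromethanesulfonate
Conditions: DDQ, CH2Cl2/pH 7 buffer, 0 °C
Reagents that add atoms: none
Why: Oxidative cleavage of a 4-methoxybenzyl ether with DDQ in buffered wet dichloromethane spares silyl ethers and an electron-poor enol triflate, and it is placed before the electron-rich diene exists.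

Step 11
Reactants: 15 (3S,4S,5S,6S)-6-(hydroxymethyl)-4-methyl-3,4,5-tris[(triethylsilyl)oxy]cyclohex-1-en-1-yl trifluoromethanesulfonate; 16 tributyl(vinyl)stannane
Product: 17 [(1S,4S,5S,6S)-2-ethenyl-5-methyl-4,5,6-tris(triethylsilyloxy)cyclohex-2-en-1-yl]methanol
Conditions: Pd(PPh3)4 (5 mol %), LiCl, THF, 65 °C
Reagents that add atoms: none
Why: Stille coupling of an enol triflate with a vinylstannane under zerovalent palladium catalysis with LiCl is a standard route to 1,3-dienes and tolerates the free primary alcohol and the allylic silyl ether.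

**Side chain (steps 12–19)**

Step 12
Reactants: 18 L-isoleucine
Product: 19 (2S,3S)-2-hydroxy-3-methylpentanoic acid
Conditions: NaNO2, 1 M H2SO4, H2O, 0 °C to rt
Reagents that add atoms: water, O
Why: Diazotisation of an α-amino acid in dilute acid gives the α-hydroxy acid with net retention through double inversion by the neighbouring carboxylate, so C4' and C5' of the target come directly from L-isoleucine.

Step 13
Reactants: 19 (2S,3S)-2-hydroxy-3-methylpentanoic acid
Product: 20 (2S,3S)-2-hydroxy-N-methoxy-N,3-dimethylpentanamide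
Conditions: MeNH(OMe)·HCl, EDC·HCl, HOBt, N-methylmorpholine, CH2Cl2, 0 °C to rt
Reagents that add atoms: N,O-dimethylhydroxylamine hydrochloride, CNOC.Cl
Why: Carbodiimide amide coupling of an α-hydroxy acid with N,O-dimethylhydroxylamine should give the Weinreb amide without hydroxyl protection and without epimerisation.

Step 14
Reactants: 20 (2S,3S)-2-hydroxy-N-methoxy-N,3-dimethylpentanamide
Product: 21 (5S,6S)-5-hydroxy-2,6-dimethyloct-2-en-4-one
Conditions: Me2C=CHMgBr (3 equiv), THF, 0 °C; aq. NH4Cl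
Reagents that add atoms: 2-methylprop-1-enylmagnesium bromide, CC(C)=C[Mg]Br
Why: In this Weinreb ketone synthesis the alkenyl Grignard reagent first deprotonates the hydroxyl and then adds once to the amide, and the β,β-disubstituted enone formed is not prone to conjugate addition or polymerisation.

Step 15
Reactants: 21 (5S,6S)-5-hydroxy-2,6-dimethyloct-2-en-4-one
Product: 22 (4R,5S,6S)-2,4,6-trimethyloct-2-ene-4,5-diol
Conditions: MeMgBr (3 equiv), THF, −78 to −40 °C; aq. NH4Cl
Reagents that add atoms: methylmagnesium bromide, C[Mg]Br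
Why: In this chelation-controlled 1,2-addition (Cram chelate) the magnesium alkoxide and the ketone oxygen form a five-membered chelate and the methyl group should enter from the side of the small α-hydrogen, which sets C3' (R) with its oxygen anti to the C4' oxygen along the chain that runs into the alkene.

Step 16
Reactants: 22 (4R,5S,6S)-2,4,6-trimethyloct-2-ene-4,5-diol
Product: 23 (4R,5S,6S)-2,4,6-trimethyl-4,5-bis[(triethylsilyl)oxy]oct-2-ene
Conditions: Et3SiOTf (3 equiv), 2,6-lutidine, CH2Cl2, −78 °C to rt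
Reagents that add atoms: triethylsilyl trifluoromethanesulfonate, CC[Si](CC)(CC)OS(=O)(=O)C(F)(F)F
Why: Silylation with a silyl triflate should cap the secondary and the tertiary hydroxyl in one operation.

Step 17
Reactants: 23 (4R,5S,6S)-2,4,6-trimethyl-4,5-bis[(triethylsilyl)oxy]oct-2-ene
Product: 25 (2S,3S,4S)-2,4-dimethyl-2,3-bis[(triethylsilyl)oxy]hexanal, via secondary ozonide 24 (not isolated)
Conditions: O3, CH2Cl2, −78 °C; then PPh3, −78 °C to rt
Reagents that add atoms: ozone, [O-][O+]=O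
Why: Ozonolysis with reductive work-up cleaves the only alkene to an aldehyde that has no α-hydrogen and so cannot epimerise.

Step 18
Reactants: 25 (2S,3S,4S)-2,4-dimethyl-2,3-bis[(triethylsilyl)oxy]hexanal
Product: 26 methyl (2E,4R,5S,6S)-4,6-dimethyl-4,5-bis[(triethylsilyl)oxy]oct-2-enoate
Conditions: Ph3P=CHCO2Me, toluene, 80 °C
Reagents that add atoms: methyl (triphenylphosphoranylidene)acetate, COC(=O)C=P(c1ccccc1)(c1ccccc1)c1ccccc1
Why: The Wittig reaction of a stabilised ylide with a hindered, non-enolisable aldehyde should give the (E)-enoate, the C1'=C2' bond of the target.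

Step 19
Reactants: 26 methyl (2E,4R,5S,6S)-4,6-dimethyl-4,5-bis[(triethylsilyl)oxy]oct-2-enoate
Product: 27 (2E,4R,5S,6S)-4,6-dimethyl-4,5-bis[(triethylsilyl)oxy]oct-2-enoic acid
Conditions: LiOH·H2O, THF/MeOH/H2O, rt; then 1 M HCl to pH 4, 0 °C
Reagents that add atoms: lithium hydroxide, [Li+].[OH-]
Why: Saponification of a methyl enoate is routine, the hindered triethylsilyl ethers tolerate aqueous base, and acidification only to pH 4 in the cold avoids acid cleavage.

**Union, key step and end game (steps 20–23)**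

Step 20
Reactants: 17 [(1S,4S,5S,6S)-2-ethenyl-5-methyl-4,5,6-tris(triethylsilyloxy)cyclohex-2-en-1-yl]methanol; 27 (2E,4R,5S,6S)-4,6-dimethyl-4,5-bis[(triethylsilyl)oxy]oct-2-enoic acid
Product: 28 [(1S,4S,5S,6S)-2-ethenyl-5-methyl-4,5,6-tris(triethylsilyloxy)cyclohex-2-en-1-yl]methyl (2E,4R,5S,6S)-4,6-dimethyl-4,5-bis(triethylsilyloxy)oct-2-enoate
Conditions: DCC, DMAP, CH2Cl2, 0 °C to rt
Reagents that add atoms: none
Why: Steglich esterification of a primary alcohol joins the two fragments under neutral conditions that spare the silyl ethers, the diene and the (E)-alkene.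

Step 21
Reactants: 28 [(1S,4S,5S,6S)-2-ethenyl-5-methyl-4,5,6-tris(triethylsilyloxy)cyclohex-2-en-1-yl]methyl (2E,4R,5S,6S)-4,6-dimethyl-4,5-bis(triethylsilyloxy)oct-2-enoate
Product: 30 (6S,7S,8S,8aS)-3-[(1E,3R,4S,5S)-3,5-dimethyl-3,4-bis(triethylsilyloxy)hept-1-en-1-yl]-7-methyl-6,7,8-tris(triethylsilyloxy)-6,7,8,8a-tetrahydro-1H-isochromene, via C4 titanium alkylidene 29 (not isolated)
Conditions: TiCl4, TMEDA, Zn, PbCl2 (cat.), CH3CHBr2, THF/CH2Cl2, 0 to 65 °C
Reagents that add atoms: none
Why: The low-valent titanium ethylidene made from TiCl4, Zn, PbCl2, TMEDA and CH3CHBr2 should exchange with the monosubstituted C4=CH2 terminus of the diene (propene leaves) to put titanium on C4 (29), this alkylidene should add [2+2] across the ester C3=O to an oxatitanacyclobutane, and cycloreversion should expel a titanium oxo species and leave the C3=C4 enol ether. The closest known reaction type is the titanium-alkylidene olefinic ester cyclisation that makes six-membered cyclic enol ethers, applied here to a conjugated ester and a dienyl alkene. Ring B closes in the 6-exo sense on the carbonyl group (C4 attacks C3 with the carbonyl oxygen outside the forming ring), and the new double bond ends up endocyclic. No stereocentre is formed, and none of the existing centres is α to a carbonyl group that the reagent could enolise. The step needs the alkylidene to load on the terminal vinyl group and not on the trisubstituted C4a=C5 or on the C1'=C2' alkene, which is electron-poor, 1,2-disubstituted and flanked by the quaternary C3'; it also needs carbonyl–olefin metathesis to beat simple ethylidenation of the ester, which the intramolecular six-membered closure favours. The ester is the only carbonyl group present, the amine-ligated reagent is only weakly Lewis acidic, and all five hydroxyls are silylated.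

Step 22
Reactants: 30 (6S,7S,8S,8aS)-3-[(1E,3R,4S,5S)-3,5-dimethyl-3,4-bis(triethylsilyloxy)hept-1-en-1-yl]-7-methyl-6,7,8-tris(triethylsilyloxy)-6,7,8,8a-tetrahydro-1H-isochromene
Product: 31 (6S,7S,8S,8aS)-3-[(1E,3R,4S,5S)-3,4-dihydroxy-3,5-dimethylhept-1-en-1-yl]-7-methyl-6,7,8,8a-tetrahydro-1H-isochromene-6,7,8-triol
Conditions: Bu4NF (8 equiv), THF, 0 °C to rt
Reagents that add atoms: none
Why: Fluoride cleavage of the five triethylsilyl ethers under basic conditions avoids acid, which would ionise the C6 carbinol now that it is a doubly vinylogous acetal (O2–C3=C4–C4a=C5–C6–O).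

Step 23
Reactants: 31 (6S,7S,8S,8aS)-3-[(1E,3R,4S,5S)-3,4-dihydroxy-3,5-dimethylhept-1-en-1-yl]-7-methyl-6,7,8,8a-tetrahydro-1H-isochromene-6,7,8-triol
Product: 32 (7R,8S,8aS)-3-[(1E,3R,4S,5S)-3,4-dihydroxy-3,5-dimethylhept-1-en-1-yl]-7,8-dihydroxy-7-methyl-1,7,8,8a-tetrahydro-6H-isochromen-6-one
Conditions: MnO2 (activated, excess), EtOAc, rt
Reagents that add atoms: none
Why: Activated MnO2 oxidises only allylic alcohols, so the C6 carbinol (allylic to C5=C4a and conjugated with the trienyl ether) should go to the ketone, while the saturated secondary C8 and C4' hydroxyls and the tertiary C7 and C3' hydroxyls stay.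

**Compound list**

1 | 3-[(4-methoxybenzyl)oxy]propanoic acid | COc1ccc(COCCC(=O)O)cc1 | starting material
2 | (S)-4-benzyloxazolidin-2-one | O=C1N[C@@H](Cc2ccccc2)CO1 | starting material
3 | 3-[(4-methoxybenzyl)oxy]propanoic pivalic anhydride (not isolated) | COc1ccc(COCCC(=O)OC(=O)C(C)(C)C)cc1 | intermediate
4 | (S)-4-benzyl-3-{3-[(4-methoxybenzyl)oxy]propanoyl}oxazolidin-2-one | COc1ccc(COCCC(=O)N2[C@@H](Cc3ccccc3)COC2=O)cc1 | intermediate
5 | methacrolein (2-methylprop-2-enal) | CC(=C)C=O | starting material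
6 | dibutylboron Z-enolate of 4 (not isolated) | COc1ccc(COC/C=C(\OB(CCCC)CCCC)N2[C@@H](Cc3ccccc3)COC2=O)cc1 | intermediate
7 | (S)-4-benzyl-3-[(2S,3S)-3-hydroxy-2-{[(4-methoxybenzyl)oxy]methyl}-4-methylpent-4-enoyl]oxazolidin-2-one | COc1ccc(COC[C@H](C(=O)N2[C@@H](Cc3ccccc3)COC2=O)[C@H](O)C(C)=C)cc1 | intermediate
8 | (2S,3S)-3-hydroxy-N-methoxy-2-{[(4-methoxybenzyl)oxy]methyl}-N,4-dimethylpent-4-enamide | COc1ccc(COC[C@H](C(=O)N(C)OC)[C@H](O)C(C)=C)cc1 | intermediate
9 | (2S,3S)-N-methoxy-2-{[(4-methoxybenzyl)oxy]methyl}-N,4-dimethyl-3-[(triethylsilyl)oxy]pent-4-enamide | COc1ccc(COC[C@H](C(=O)N(C)OC)[C@H](O[Si](CC)(CC)CC)C(C)=C)cc1 | intermediate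
10 | (5S,6S)-5-{[(4-methoxybenzyl)oxy]methyl}-7-methyl-6-[(triethylsilyl)oxy]octa-1,7-dien-4-one | COc1ccc(COC[C@H](C(=O)CC=C)[C@H](O[Si](CC)(CC)CC)C(C)=C)cc1 | intermediate
11 | (5S,6S)-6-{[(4-methoxybenzyl)oxy]methyl}-4-methyl-5-[(triethylsilyl)oxy]cyclohex-3-en-1-one | COc1ccc(COC[C@H]2[C@H](O[Si](CC)(CC)CC)C(C)=CCC2=O)cc1 | intermediate
12 | (2S,3S,4S,5S)-4,5-dihydroxy-2-{[(4-methoxybenzyl)oxy]methyl}-4-methyl-3-[(triethylsilyl)oxy]cyclohexan-1-one | COc1ccc(COC[C@H]2[C@H](O[Si](CC)(CC)CC)[C@@](C)(O)[C@@H](O)CC2=O)cc1 | intermediate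
13 | (2S,3S,4S,5S)-2-{[(4-methoxybenzyl)oxy]methyl}-4-methyl-3,4,5-tris[(triethylsilyl)oxy]cyclohexan-1-one | COc1ccc(COC[C@H]2[C@H](O[Si](CC)(CC)CC)[C@@](C)(O[Si](CC)(CC)CC)[C@@H](O[Si](CC)(CC)CC)CC2=O)cc1 | intermediate
14 | (3S,4S,5S,6S)-6-{[(4-methoxybenzyl)oxy]methyl}-4-methyl-3,4,5-tris[(triethylsilyl)oxy]cyclohex-1-en-1-yl trifluoromethanesulfonate | COc1ccc(COC[C@H]2[C@H](O[Si](CC)(CC)CC)[C@@](C)(O[Si](CC)(CC)CC)[C@@H](O[Si](CC)(CC)CC)C=C2OS(=O)(=O)C(F)(F)F)cc1 | intermediate
15 | (3S,4S,5S,6S)-6-(hydroxymethyl)-4-methyl-3,4,5-tris[(triethylsilyl)oxy]cyclohex-1-en-1-yl trifluoromethanesulfonate | OC[C@H]1[C@H](O[Si](CC)(CC)CC)[C@@](C)(O[Si](CC)(CC)CC)[C@@H](O[Si](CC)(CC)CC)C=C1OS(=O)(=O)C(F)(F)F | intermediate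
16 | tributyl(vinyl)stannane | C=C[Sn](CCCC)(CCCC)CCCC | starting material
17 | [(1S,4S,5S,6S)-2-ethenyl-5-methyl-4,5,6-tris(triethylsilyloxy)cyclohex-2-en-1-yl]methanol | OC[C@H]1[C@H](O[Si](CC)(CC)CC)[C@@](C)(O[Si](CC)(CC)CC)[C@@H](O[Si](CC)(CC)CC)C=C1C=C | intermediate
18 | L-isoleucine | CC[C@H](C)[C@H](N)C(=O)O | starting material
19 | (2S,3S)-2-hydroxy-3-methylpentanoic acid | CC[C@H](C)[C@H](O)C(=O)O | intermediate
20 | (2S,3S)-2-hydroxy-N-methoxy-N,3-dimethylpentanamide | CC[C@H](C)[C@H](O)C(=O)N(C)OC | intermediate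
21 | (5S,6S)-5-hydroxy-2,6-dimethyloct-2-en-4-one | CC[C@H](C)[C@H](O)C(=O)C=C(C)C | intermediate
22 | (4R,5S,6S)-2,4,6-trimethyloct-2-ene-4,5-diol | CC[C@H](C)[C@H](O)[C@](C)(O)C=C(C)C | intermediate
23 | (4R,5S,6S)-2,4,6-trimethyl-4,5-bis[(triethylsilyl)oxy]oct-2-ene | CC[C@H](C)[C@H](O[Si](CC)(CC)CC)[C@](C)(O[Si](CC)(CC)CC)C=C(C)C | intermediate
24 | secondary ozonide of 23, a 3-substituted 5,5-dimethyl-1,2,4-trioxolane (not isolated) | CC[C@H](C)[C@H](O[Si](CC)(CC)CC)[C@](C)(O[Si](CC)(CC)CC)C1OOC(C)(C)O1 | intermediate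
25 | (2S,3S,4S)-2,4-dimethyl-2,3-bis[(triethylsilyl)oxy]hexanal | CC[C@H](C)[C@H](O[Si](CC)(CC)CC)[C@](C)(O[Si](CC)(CC)CC)C=O | intermediate
26 | methyl (2E,4R,5S,6S)-4,6-dimethyl-4,5-bis[(triethylsilyl)oxy]oct-2-enoate | CC[C@H](C)[C@H](O[Si](CC)(CC)CC)[C@](C)(O[Si](CC)(CC)CC)/C=C/C(=O)OC | intermediate
27 | (2E,4R,5S,6S)-4,6-dimethyl-4,5-bis[(triethylsilyl)oxy]oct-2-enoic acid | CC[C@H](C)[C@H](O[Si](CC)(CC)CC)[C@](C)(O[Si](CC)(CC)CC)/C=C/C(=O)O | intermediate
28 | [(1S,4S,5S,6S)-2-ethenyl-5-methyl-4,5,6-tris(triethylsilyloxy)cyclohex-2-en-1-yl]methyl (2E,4R,5S,6S)-4,6-dimethyl-4,5-bis(triethylsilyloxy)oct-2-enoate (precursor of the key step) | CC[C@H](C)[C@H](O[Si](CC)(CC)CC)[C@](C)(O[Si](CC)(CC)CC)/C=C/C(=O)OC[C@H]1[C@H](O[Si](CC)(CC)CC)[C@@](C)(O[Si](CC)(CC)CC)[C@@H](O[Si](CC)(CC)CC)C=C1C=C | intermediate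
29 | C4 titanium alkylidene of 28, terminal CH2 replaced by TiCl2, TMEDA not drawn (not isolated) | CC[C@H](C)[C@H](O[Si](CC)(CC)CC)[C@](C)(O[Si](CC)(CC)CC)/C=C/C(=O)OC[C@H]1[C@H](O[Si](CC)(CC)CC)[C@@](C)(O[Si](CC)(CC)CC)[C@@H](O[Si](CC)(CC)CC)C=C1C=[Ti](Cl)Cl | intermediate
30 | (6S,7S,8S,8aS)-3-[(1E,3R,4S,5S)-3,5-dimethyl-3,4-bis(triethylsilyloxy)hept-1-en-1-yl]-7-methyl-6,7,8-tris(triethylsilyloxy)-6,7,8,8a-tetrahydro-1H-isochromene (product of the key step) | CC[C@H](C)[C@H](O[Si](CC)(CC)CC)[C@](C)(O[Si](CC)(CC)CC)/C=C/C1=CC2=C[C@H](O[Si](CC)(CC)CC)[C@](C)(O[Si](CC)(CC)CC)[C@@H](O[Si](CC)(CC)CC)[C@@H]2CO1 | intermediate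
31 | (6S,7S,8S,8aS)-3-[(1E,3R,4S,5S)-3,4-dihydroxy-3,5-dimethylhept-1-en-1-yl]-7-methyl-6,7,8,8a-tetrahydro-1H-isochromene-6,7,8-triol | CC[C@H](C)[C@H](O)[C@](C)(O)/C=C/C1=CC2=C[C@H](O)[C@](C)(O)[C@@H](O)[C@@H]2CO1 | intermediate
32 | (7R,8S,8aS)-3-[(1E,3R,4S,5S)-3,4-dihydroxy-3,5-dimethylhept-1-en-1-yl]-7,8-dihydroxy-7-methyl-1,7,8,8a-tetrahydro-6H-isochromen-6-one | CC[C@H](C)[C@H](O)[C@](C)(O)/C=C/C1=CC2=CC(=O)[C@](C)(O)[C@@H](O)[C@@H]2CO1 | target

**Step count and risks**

Total step count: 23 (11 for ring A, 8 for the side-chain acid, 4 for union, key step and end game).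
Longest linear sequence: 15 steps (steps 1–11 and 20–23).

Steps most likely to fail:

1. Step 21. The titanium ethylidene may only ethylidenate the conjugated ester, or may fail to exchange with the diene terminus, so that no ring closes. Fallback: setting out from 28, methylenation of the ester carbonyl with Cp2TiMe2 (toluene, 70 °C, dark) would give the acyclic C3 methylidene enol ether F1. Ring-closing metathesis of its C4 vinyl group with the new 1,1-disubstituted enol ether alkene, under the second-generation Grubbs catalyst, would form the same C3=C4 bond with loss of ethylene. The sequence comes back to the route at 30.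

2. Step 6. The allyl double bond may migrate into conjugation with the ketone before the ring closes, or the β,γ-unsaturated ketone may lose its C8 silyloxy group and aromatise. Fallback: setting out from 9, reduction with i-Bu2AlH (THF, −78 °C) would give the aldehyde F2, and addition of CH2=CHCH2MgBr would give the homoallylic alcohols F3 (both C4a epimers). Ring-closing metathesis would then give the cyclohexenols F4, and oxidation with Dess–Martin periodinane buffered with NaHCO3 would give the ketone, so that the carbonyl group appears only after the ring has formed. The sequence comes back to the route at 11.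

3. Step 22. The polyol with a free C6 carbinol on the trienyl ether may ionise or decompose during desilylation or isolation. Fallback: setting out from 30, direct oxidation of the electron-rich allylic C6 silyl ether with DDQ (CH2Cl2, pH 7 buffer, 0 °C; hydride abstraction at C6 and loss of the silyl group) would give the tetrakis(triethylsilyl) ketone F5. HF·pyridine in THF/pyridine would then remove the four remaining silyl groups from the acid-tolerant vinylogous ester, so that no free C6 carbinol is ever handled. The sequence comes back to the route at 32.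

**Further compounds**

F1 | step 21 | C3 methylidene enol ether of 28 (ester C=O replaced by C=CH2) | CC[C@H](C)[C@H](O[Si](CC)(CC)CC)[C@](C)(O[Si](CC)(CC)CC)/C=C/C(=C)OC[C@H]1[C@H](O[Si](CC)(CC)CC)[C@@](C)(O[Si](CC)(CC)CC)[C@@H](O[Si](CC)(CC)CC)C=C1C=C
F2 | step 6 | (2S,3S)-2-{[(4-methoxybenzyl)oxy]methyl}-4-methyl-3-[(triethylsilyl)oxy]pent-4-enal | COc1ccc(COC[C@H](C=O)[C@H](O[Si](CC)(CC)CC)C(C)=C)cc1
F3 | step 6 | homoallylic alcohols from F2 and the allyl Grignard reagent, 5-{[(4-methoxybenzyl)oxy]methyl}-7-methyl-6-[(triethylsilyl)oxy]octa-1,7-dien-4-ol, both C4a epimers | COc1ccc(COC[C@H](C(O)CC=C)[C@H](O[Si](CC)(CC)CC)C(C)=C)cc1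
F4 | step 6 | cyclohexenols, 6-{[(4-methoxybenzyl)oxy]methyl}-4-methyl-5-[(triethylsilyl)oxy]cyclohex-3-en-1-ol, both C4a epimers | COc1ccc(COC[C@H]2[C@H](O[Si](CC)(CC)CC)C(C)=CCC2O)cc1
F5 | step 22 | tetrakis(triethylsilyl) ether of the target (silyl groups on the C7, C8, C3' and C4' oxygens, C6 ketone) | CC[C@H](C)[C@H](O[Si](CC)(CC)CC)[C@](C)(O[Si](CC)(CC)CC)/C=C/C1=CC2=CC(=O)[C@](C)(O[Si](CC)(CC)CC)[C@@H](O[Si](CC)(CC)CC)[C@@H]2CO1
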